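The easy step comes first: the first reading of a run, divided by its time, is taken as the making rate of the complex with one exchanged, in fractions of the charge per minute. The dusk run gives 0.281 min⁻¹. Later the dusk readings lie close together, 21.2% at 2.00 min and at 2.50 min. With a scatter of 0.3 percentage points, equal readings do not show that the curve has stopped, so treating making and loss as level there is an approximation of this reckoning.

| flask | starting complex | incoming ligand | remark | time |
|---|---|---|---|---|
| midnight | 0.070 M | 1 equiv | run made earlier |  |
| dusk | 0.11 M | 1 equiv | run made earlier |  |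
| dawn | 0.050 M | 1.5 equiv | run made earlier |  |
| flask | 0.050 M | 1.00 equiv |  | 4.0 min |

| run | time / min | complex with one exchanged / % |
|---|---|---|
| midnight | 0.167 | 3.1 |
| midnight | 0.500 | 8.4 |
| midnight | 0.833 | 11.5 |
| midnight | 1.33 | 14.8 |
| midnight | 2.00 | 17.3 |
| midnight | 2.50 | 18.5 |
| dusk | 0.167 | 4.7 |
| dusk | 0.500 | 11.3 |
| dusk | 0.833 | 16.0 |
| dusk | 1.33 | 18.6 |
| dusk | 2.00 | 21.2 |
| dusk | 2.50 | 21.2 |
| dawn | 0.200 | 4.1 |
| dawn | 0.667 | 10.7 |
| dawn | 1.00 | 14.1 |
| dawn | 1.50 | 16.8 |
| dawn | 2.50 | 20.1 |

(scatter of a reading: 0.3 percentage points)
- the numbers in the tables scatter by 0.3 percentage points (one standard deviation)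
- equivalents of incoming ligand to starting complex, everything else as given, that leave most complex with one exchanged at 4.0 min
- the amount of complex with one exchanged then, in percent of the starting complex charged
- the amount of complex with one exchanged with the amounts as given

With equal charges, starting complex and incoming ligand each keep a fraction 1/(1 + rate × time) if they react one for one, and making falls with its square. With that approximation, at these last dusk readings:

fraction left = 0.612
21.2% / (0.281 min⁻¹ × 0.375) = 2.01 min

This is the holding time: standing amount over making rate, an estimate read from scattered readings.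

For whoever takes over the flask: the dawn run, scaled to 1.00 equiv, gives a making rate of 0.137 min⁻¹. The reckoning sets what stands at 4.0 min equal to the holding time multiplied by the making rate one holding time earlier, at 1.99 min:

fraction left = 0.786
standing = 0.137 min⁻¹ × 0.618 × 2.01 min = 17.0%

The forecast says 19%, above this reckoning, and 20% at 1.35 equiv, adding “The optimum is flat, and the gain is small”.

The flask gives 17.7%, and 25.6% at 3.19 equiv. At 4.00 min it also holds 10.5% of isomer of the product. From the 77.9% of starting complex and 74.3% of incoming ligand at 2.00 min, the holding time gives 15.9%.

    starting complex + incoming ligand ⇌ leaving ligand + complex with one exchanged (K = 0.570, k = 0.0499 L mol⁻¹ s⁻¹)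
    complex with three exchanged + incoming ligand ⇌ leaving ligand + complex with four exchanged (K = 0.196, k = 0.00195 L mol⁻¹ s⁻¹)
    complex with two exchanged + incoming ligand ⇌ leaving ligand + complex with three exchanged (K = 0.400, k = 0.102 L mol⁻¹ s⁻¹)
    complex with one exchanged ⇌ isomer of the product (K = 1.16, k = 0.00500 s⁻¹)
    incoming ligand → decomposition product (k = 6.83 × 10⁻⁶ s⁻¹)
    leaving ligand → by-product carried off (k = 0.00345 s⁻¹)
    complex with one exchanged + incoming ligand ⇌ leaving ligand + complex with two exchanged (K = 0.200, k = 0.0751 L mol⁻¹ s⁻¹)

With 0.250 equiv in the same flask, the ligand's fraction left is taken as exponential, and the holding time gives 5.24%. The computed amount is 6.37%.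

(The readings stem from a simulated flask for an exercise; noise was put on by code.)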